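The data were computed with constants of no real substance.

Target is what stands in the electrophile's ledger once two other lines are closed: electrophile left, and isomer of the product.

| flask | electrophile | nucleophile | free base | remark | time |
|---|---|---|---|---|---|
| Thursday's | 0.10 M | 0.060 M | 0.10 M | run made earlier |  |
| Tuesday's | 0.10 M | 0.24 M | 0.10 M | run made earlier |  |
| flask | 0.10 M | 0.120 M | 0.100 M |  | 1.0 h |

| run | time / min | target / % | electrophile / % |
|---|---|---|---|
| Thursday's | 5.00 | 4.0 | 95.4 |
| Thursday's | 12.0 | 9.9 | 89.1 |
| Thursday's | 25.0 | 15.1 | 83.8 |
| Thursday's | 60.0 | 20.5 | 70.6 |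
| Tuesday's | 15.0 | 37.9 | 59.2 |
| Tuesday's | 30.0 | 51.1 | 40.5 |
| Tuesday's | 50.0 | 56.2 | 26.1 |
| Tuesday's | 60.0 | 54.5 | 21.0 |

(scatter of a reading: 1 percentage point)

* how much target the flask holds at 1.0 h, in percent of the electrophile charged
* how much electrophile the flask holds at 1.0 h, in percent of the electrophile charged
* concentration of nucleophile at 1.0 h, in M

- the numbers in the tables scatter by 1 percentage point (one standard deviation)
- reactions considered so far: electrophile + nucleophile -> acid set free + target; nucleophile + acid set free <-> protonated nucleophile; acid set free + free base <-> salt of the base; target <-> isomer of the product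

First line, electrophile left. I count turnovers as the logarithm of charge over what is left. At 60.0 min, Thursday's run stands at 0.348 and Tuesday's at 1.56. Per nucleophile charged that is 5.80 M⁻¹ and 6.50 M⁻¹, so I average them. So I reckon 0.738 turnovers for the flask in 1.0 h, which would keep 47.8 % of its electrophile.

Second line, isomer. Thursday's run has spent 29.4 % of its electrophile, and a share 0.303 of that is missing from target. Tuesday's run has spent 79.0 %, with a share 0.310 missing, on 4.00 times the nucleophile. I book the missing part as isomer. The leak is 0.00511 min⁻¹, the share of spent electrophile standing as isomer per minute of run.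

Closing the books for the flask, the share is 0.306, so isomer takes 16.0 % and target keeps 36.2 %. By this reckoning coupling leaves the flask's nucleophile 56.5 % of its charge, and whatever sits as protonated nucleophile still comes off that, unread.

The forecast says 38 % target (34.5 % to 41 %), 48 % electrophile and 0.06 M nucleophile, and of the missing balance that it “tracks the time-integral of target”.

The flask gives 36.9 % target, 48.7 % electrophile and 0.0453 M nucleophile.

    electrophile + nucleophile → acid set free + target (k = 0.00300 M⁻¹ s⁻¹)
    nucleophile + acid set free ⇌ protonated nucleophile, settled at all times (K = 150 M⁻¹)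
    acid set free + free base ⇌ salt of the base (K = 24000 M⁻¹, k = 0.0330 M⁻¹ s⁻¹)
    target ⇌ isomer of the product (K = 3.10, k = 1.60 × 10⁻⁴ s⁻¹)

The isomer share of spent electrophile in this flask is 0.280 at 1.00 h, against the leak's 0.306. Each step taken net, target in this flask is made 4.55 times as fast as it is used up at 0.295 h. By 1.00 h that ratio is down to 1.28, still above one, so target in this flask is still gaining. In the neighbour flask read at 25 min, the leak gives a share of 0.128, which on the 32.1 % spent there comes to 4.10 % isomer, and that flask holds 4.02 %.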